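**Retrosynthetic overview**

- Feature: the only ring to be built is the oxirane, and it is terminal. Its C2 is quaternary (aryl and CH2O-pentanoyl) and its C3 is a bare CH2, so C2–C3 and C3–O are cut together to leave an aryl ketone C=O plus one CH2 from a sulfoxonium ylide.
- Ketone 11, ArC(=O)CH2OPMB, is cut at the aryl–carbonyl bond into an aryllithium (from methyl 4-bromo-3-hydroxybenzoate after O-allylation, reduction and silylation) and the Weinreb amide of PMB-protected glycolic acid. Every oxygen is an ether at this stage.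
- Ring order: the benzene ring is bought; the oxirane is closed in step 7 by catalytic enantioselective methylene transfer, which also sets the only stereocentre.
- Endgame on the epoxide: PMB off and pentanoate on, allyl off with the phenol handed to isobutyric anhydride as a tin phenoxide, silyl ether off last.

Key step: step 7

Assumption: which antipode of the binaphthoxide catalyst attacks the required carbonyl face of this α-alkoxymethyl ketone cannot be fixed in advance; the route is written with the complex from (R)-BINOL, to be exchanged for the complex from (S)-BINOL if the first run shows the mirror-image product.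

**Route**

Step 1
Reactants: 1 methyl 4-bromo-3-hydroxybenzoate
Product: 2 methyl 4-bromo-3-(prop-2-en-1-yloxy)benzoate
Conditions: allyl bromide, K2CO3, DMF, rt
Reagents that add atoms: allyl bromide, C=CCBr
Why: Williamson O-alkylation of the phenoxide with a reactive allylic bromide, under carbonate conditions that leave the methyl ester and the aryl bromide untouched.

Step 2
Reactants: 2 methyl 4-bromo-3-(prop-2-en-1-yloxy)benzoate
Product: 3 [4-bromo-3-(prop-2-en-1-yloxy)phenyl]methanol
Conditions: i-Bu2AlH (2.3 equiv), CH2Cl2, −78 °C to 0 °C; aqueous potassium sodium tartrate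
Reagents that add atoms: none
Why: Hydride reduction of the aryl ester to the benzylic alcohol with i-Bu2AlH at low temperature, which should not touch the aryl bromide or the allyl ether.

Step 3
Reactants: 3 [4-bromo-3-(prop-2-en-1-yloxy)phenyl]methanol
Product: 4 {[4-bromo-3-(prop-2-en-1-yloxy)phenyl]methoxy}tri(propan-2-yl)silane
Conditions: i-Pr3SiCl, imidazole, DMF, rt
Reagents that add atoms: triisopropylsilyl chloride, CC(C)[Si](Cl)(C(C)C)C(C)C
Why: Imidazole-promoted silylation of the primary benzylic alcohol gives an ether that should withstand butyllithium, the ylide and DDQ.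

Step 4
Reactants: 5 (4-methoxyphenyl)methanol; 6 2-chloro-N-methoxy-N-methylacetamide
Product: 8 N-methoxy-2-[(4-methoxyphenyl)methoxy]-N-methylacetamide, via sodium alkoxide 7 (not isolated)
Conditions: NaH, THF, 0 °C; then 6, 0 °C to rt
Reagents that add atoms: sodium hydride, [Na+].[H-] (its sodium is carried only in intermediate 7)
Why: Williamson ether synthesis in which the alkoxide displaces the carbonyl-activated α-chloride by SN2 faster than it attacks the weakly electrophilic Weinreb amide carbonyl.

Step 5
Reactants: 4 {[4-bromo-3-(prop-2-en-1-yloxy)phenyl]methoxy}tri(propan-2-yl)silane; 8 N-methoxy-2-[(4-methoxyphenyl)methoxy]-N-methylacetamide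
Product: 11 2-[(4-methoxyphenyl)methoxy]-1-[2-(prop-2-en-1-yloxy)-4-({[tri(propan-2-yl)silyl]oxy}methyl)phenyl]ethan-1-one, via aryllithium 9 (not isolated), via lithium hemiaminal chelate 10 (not isolated)
Conditions: n-BuLi (1.05 equiv), THF, −78 °C; then 8, −78 °C to −30 °C; aqueous NH4Cl
Reagents that add atoms: n-butyllithium, [Li]CCCC (its lithium is carried only in intermediates 9 and 10)
Why: Bromine–lithium exchange at −78 °C should outrun cyclisation onto or deprotonation of the allyl ether, and the Weinreb ketone synthesis stops at one addition because the N-methoxy chelate 10 holds until the quench.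

Step 6
Reactants: 12 trimethylsulfoxonium chloride
Product: 13 dimethyloxosulfonium methylide
Conditions: NaH, THF, reflux; filtered under argon and kept as a titrated THF solution
Reagents that add atoms: none
Why: Deprotonation of the sulfoxonium salt gives the stabilised ylide, and starting from the chloride lets the insoluble NaCl be filtered off so that little halide is carried into the lithium sites of the catalyst.

Step 7
Reactants: 11 2-[(4-methoxyphenyl)methoxy]-1-[2-(prop-2-en-1-yloxy)-4-({[tri(propan-2-yl)silyl]oxy}methyl)phenyl]ethan-1-one; 13 dimethyloxosulfonium methylide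
Product: 15 (2R)-2-{[(4-methoxyphenyl)methoxy]methyl}-2-[2-(prop-2-en-1-yloxy)-4-({[tri(propan-2-yl)silyl]oxy}methyl)phenyl]oxirane, via betaine 14 (not isolated)
Conditions: LaLi3(binaphthoxide)3 from (R)-BINOL (5 mol %; made from La(OiPr)3, (R)-BINOL and n-BuLi), tris(2,4,6-trimethoxyphenyl)phosphine oxide (5 mol %), 13 (1.2 equiv), MS 5 Å, THF, rt
Reagents that add atoms: none
Why: This is a catalytic asymmetric Corey–Chaykovsky epoxidation: the ketone of 11 is thought to be activated on the trivalent lanthanum of the heterobimetallic complex while ylide 13 is positioned through its sulfoxonium oxygen on a neighbouring lithium, so the ylide carbon adds to one carbonyl face and makes the C2–CH2 bond (betaine 14). The tertiary alkoxide of 14 then displaces dimethyl sulfoxide from the adjacent CH2 in a 3-exo-tet closure, which forms the CH2–O bond and the only ring made in the route. The closest known reaction is the same catalyst and phosphine oxide additive on aryl methyl ketones; here CH2OPMB stands where methyl would be and the aryl group carries an ortho allyloxy group, so the enantioselectivity is an extrapolation and has to be measured before material is taken on. The single stereocentre (quaternary oxirane carbon, R) is set under catalyst control in the addition step, with the chiral pocket required to tell the twisted ortho-substituted aryl group from the smaller CH2OPMB arm, since the substrate has no stereocentre of its own. Chemoselectivity rests on the substrate: all three other oxygens are ethers (PMB, allyl, silyl), so the ketone is the only electrophile and there is no acidic O–H to quench the ylide, and 1.2 equiv of ylide at room temperature should hold back ring expansion of the product to an oxetane.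

Step 8
Reactants: 15 (2R)-2-{[(4-methoxyphenyl)methoxy]methyl}-2-[2-(prop-2-en-1-yloxy)-4-({[tri(propan-2-yl)silyl]oxy}methyl)phenyl]oxirane
Product: 16 {(2S)-2-[2-(prop-2-en-1-yloxy)-4-({[tri(propan-2-yl)silyl]oxy}methyl)phenyl]oxiran-2-yl}methanol
Conditions: DDQ (1.3 equiv), CH2Cl2/aqueous NaH2PO4–Na2HPO4 (pH 7), 0 °C
Reagents that add atoms: none
Why: Oxidative cleavage of the 4-methoxybenzyl ether by DDQ (hydride abstraction, then hydrolysis of the oxocarbenium ion), with the buffer keeping the acidic hydroquinone away from the benzylic oxirane and the allyl and silyl ethers inert to the oxidant; the descriptor changes from R to S only because the CIP ranking of the two CH2O arms changes.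

Step 9
Reactants: 16 {(2S)-2-[2-(prop-2-en-1-yloxy)-4-({[tri(propan-2-yl)silyl]oxy}methyl)phenyl]oxiran-2-yl}methanol
Product: 17 {(2R)-2-[2-(prop-2-en-1-yloxy)-4-({[tri(propan-2-yl)silyl]oxy}methyl)phenyl]oxiran-2-yl}methyl pentanoate
Conditions: (n-BuCO)2O, Et3N, DMAP (catalytic), CH2Cl2, 0 °C
Reagents that add atoms: pentanoic anhydride, CCCCC(=O)OC(=O)CCCC
Why: DMAP-catalysed acylation of the primary alcohol with the anhydride under basic, chloride-free conditions, so that no hydrogen chloride or chloride is present to open the oxirane.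

Step 10
Reactants: 17 {(2R)-2-[2-(prop-2-en-1-yloxy)-4-({[tri(propan-2-yl)silyl]oxy}methyl)phenyl]oxiran-2-yl}methyl pentanoate
Product: 19 {(2R)-2-[2-(2-methylpropanoyloxy)-4-({[tri(propan-2-yl)silyl]oxy}methyl)phenyl]oxiran-2-yl}methyl pentanoate, via tributylstannyl phenoxide 18 (not isolated)
Conditions: Pd(PPh3)4 (5 mol %), Bu3SnH (1.1 equiv, slow addition), (i-PrCO)2O (3 equiv), CH2Cl2, 0 °C to rt
Reagents that add atoms: isobutyric anhydride, CC(C)C(=O)OC(=O)C(C)C; tributyltin hydride, CCCC[SnH](CCCC)CCCC (its tin is carried only in intermediate 18)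
Why: Palladium-catalysed hydrostannolysis of the allyl aryl ether (zerovalent palladium ionises the allyl–oxygen bond, the tin hydride reduces the π-allyl complex to propene) gives the covalent tin phenoxide 18, which the anhydride present from the start should acylate at once so that no free phenol stays beside the oxirane.

Step 11
Reactants: 19 {(2R)-2-[2-(2-methylpropanoyloxy)-4-({[tri(propan-2-yl)silyl]oxy}methyl)phenyl]oxiran-2-yl}methyl pentanoate
Product: 20 {(2R)-2-[4-(hydroxymethyl)-2-(2-methylpropanoyloxy)phenyl]oxiran-2-yl}methyl pentanoate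
Conditions: Bu4NF/AcOH (1:1, 1.5 equiv), THF, 0 °C to rt
Reagents that add atoms: none
Why: Fluoride-driven cleavage of the primary benzylic silyl ether, buffered with acetic acid so that the aryl isobutyrate, the pentanoate and the oxirane should not meet free alkoxide or strong acid.

**Compound list**

1 | methyl 4-bromo-3-hydroxybenzoate | COC(=O)c1ccc(Br)c(O)c1 | starting material
2 | methyl 4-bromo-3-(prop-2-en-1-yloxy)benzoate | COC(=O)c1ccc(Br)c(OCC=C)c1 | intermediate
3 | [4-bromo-3-(prop-2-en-1-yloxy)phenyl]methanol | OCc1ccc(Br)c(OCC=C)c1 | intermediate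
4 | {[4-bromo-3-(prop-2-en-1-yloxy)phenyl]methoxy}tri(propan-2-yl)silane | C=CCOc1cc(CO[Si](C(C)C)(C(C)C)C(C)C)ccc1Br | intermediate
5 | (4-methoxyphenyl)methanol | COc1ccc(CO)cc1 | starting material
6 | 2-chloro-N-methoxy-N-methylacetamide | CON(C)C(=O)CCl | starting material
7 | sodium (4-methoxyphenyl)methanolate | COc1ccc(C[O-])cc1.[Na+] | intermediate (not isolated)
8 | N-methoxy-2-[(4-methoxyphenyl)methoxy]-N-methylacetamide | CON(C)C(=O)COCc1ccc(OC)cc1 | intermediate
9 | [2-(prop-2-en-1-yloxy)-4-({[tri(propan-2-yl)silyl]oxy}methyl)phenyl]lithium | [Li]c1ccc(CO[Si](C(C)C)(C(C)C)C(C)C)cc1OCC=C | intermediate (not isolated)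
10 | lithium 1-[methoxy(methyl)amino]-2-[(4-methoxyphenyl)methoxy]-1-[2-(prop-2-en-1-yloxy)-4-({[tri(propan-2-yl)silyl]oxy}methyl)phenyl]ethan-1-olate | COc1ccc(COCC(O[Li])(N(C)OC)c2ccc(CO[Si](C(C)C)(C(C)C)C(C)C)cc2OCC=C)cc1 | intermediate (not isolated)
11 | 2-[(4-methoxyphenyl)methoxy]-1-[2-(prop-2-en-1-yloxy)-4-({[tri(propan-2-yl)silyl]oxy}methyl)phenyl]ethan-1-one | COc1ccc(COCC(=O)c2ccc(CO[Si](C(C)C)(C(C)C)C(C)C)cc2OCC=C)cc1 | intermediate
12 | trimethylsulfoxonium chloride | C[S+](C)(C)=O.[Cl-] | starting material
13 | dimethyloxosulfonium methylide | C[S+](C)(=O)[CH2-] | intermediate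
14 | (2S)-1-(dimethyloxosulfonio)-3-[(4-methoxyphenyl)methoxy]-2-[2-(prop-2-en-1-yloxy)-4-({[tri(propan-2-yl)silyl]oxy}methyl)phenyl]propan-2-olate (betaine) | COc1ccc(COC[C@@]([O-])(c2ccc(CO[Si](C(C)C)(C(C)C)C(C)C)cc2OCC=C)C[S+](C)(C)=O)cc1 | intermediate (not isolated)
15 | (2R)-2-{[(4-methoxyphenyl)methoxy]methyl}-2-[2-(prop-2-en-1-yloxy)-4-({[tri(propan-2-yl)silyl]oxy}methyl)phenyl]oxirane | COc1ccc(COC[C@@]2(c3ccc(CO[Si](C(C)C)(C(C)C)C(C)C)cc3OCC=C)CO2)cc1 | intermediate
16 | {(2S)-2-[2-(prop-2-en-1-yloxy)-4-({[tri(propan-2-yl)silyl]oxy}methyl)phenyl]oxiran-2-yl}methanol | OC[C@@]1(c2ccc(CO[Si](C(C)C)(C(C)C)C(C)C)cc2OCC=C)CO1 | intermediate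
17 | {(2R)-2-[2-(prop-2-en-1-yloxy)-4-({[tri(propan-2-yl)silyl]oxy}methyl)phenyl]oxiran-2-yl}methyl pentanoate | CCCCC(=O)OC[C@@]1(c2ccc(CO[Si](C(C)C)(C(C)C)C(C)C)cc2OCC=C)CO1 | intermediate
18 | {(2R)-2-[2-[(tributylstannyl)oxy]-4-({[tri(propan-2-yl)silyl]oxy}methyl)phenyl]oxiran-2-yl}methyl pentanoate | CCCCC(=O)OC[C@@]1(c2ccc(CO[Si](C(C)C)(C(C)C)C(C)C)cc2O[Sn](CCCC)(CCCC)CCCC)CO1 | intermediate (not isolated)
19 | {(2R)-2-[2-(2-methylpropanoyloxy)-4-({[tri(propan-2-yl)silyl]oxy}methyl)phenyl]oxiran-2-yl}methyl pentanoate | CCCCC(=O)OC[C@@]1(c2ccc(CO[Si](C(C)C)(C(C)C)C(C)C)cc2OC(=O)C(C)C)CO1 | intermediate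
20 | {(2R)-2-[4-(hydroxymethyl)-2-(2-methylpropanoyloxy)phenyl]oxiran-2-yl}methyl pentanoate | CCCCC(=O)OC[C@@]1(c2ccc(CO)cc2OC(=O)C(C)C)CO1 | target

**Step count**

Total: 11 steps. Longest linear sequence: 9 steps (1, 2, 3, 5, 7, 8, 9, 10, 11); steps 4 and 6 make the two side reagents.

**Steps most likely to fail**

1. Step 7. The catalyst may discriminate poorly between the ortho-substituted aryl group and the CH2OPMB arm, or addition to the hindered carbonyl may be slow enough for enolisation and aldol loss of the ketone to take over. The fallback sets out from ketone 11 and comes back at epoxy alcohol 16. Wittig methylenation of 11 (Ph3PCH3Br, KOtBu, THF, 0 °C) should give the 2-arylallyl 4-methoxybenzyl ether F1. DDQ in buffered wet CH2Cl2 should then free the 2-arylprop-2-en-1-ol F2. Sharpless asymmetric epoxidation of F2 (catalytic Ti(OiPr)4, L-(+)-diisopropyl tartrate, t-BuOOH, MS 4 Å, CH2Cl2, −20 °C) should deliver 16. The natural tartrate is the one expected to give the (S)-alcohol, as it does for allyl alcohol and 2-substituted allyl alcohols, and the hydroxyl-directed oxidant should leave the allyl ether alkene alone.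

2. Step 10. The phenoxide may open the neighbouring oxirane in the instant before it is stannylated and acylated, or the hindered allyl aryl ether may ionise too slowly. The fallback sets out from ketone 11 and comes back at silyl ether 19; it puts the aryl ester in place before the oxirane exists. Pd(PPh3)4 with morpholine in THF should remove the allyl group from 11 to give the hydrogen-bonded hydroxy ketone F3. Wittig methylenation with an excess of Ph3P=CH2 should give the 2-alkenylphenol F4, and isobutyric anhydride with Et3N and DMAP the aryl isobutyrate F5. Buffered DDQ should free the allylic alcohol F6, which is handled cold to hold back transfer of the acyl group to the new hydroxyl. Sharpless asymmetric epoxidation (catalytic Ti(OiPr)4, L-(+)-diisopropyl tartrate, t-BuOOH, MS 4 Å, CH2Cl2, −20 °C) should give the (S)-epoxy alcohol F7, and pentanoic anhydride with Et3N and DMAP then leads to 19.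

3. Step 11. The basicity that comes with fluoride may cleave or shift the aryl isobutyrate, or the benzylic oxirane may open. The fallback sets out from pentanoate 17 and comes back at target 20; it removes the silyl group while no aryl ester is present. Bu4NF in THF at 0 °C should give the benzylic alcohol F8. The conditions of step 10 with only 1.05 equiv of isobutyric anhydride should then form the tin phenoxide F9 and acylate it to 20, because the tin phenoxide reacts with the anhydride without added base, conditions under which a neutral primary alcohol is acylated only slowly.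

**Further compounds**

F1 | step 7 | 1-methoxy-4-[({2-[2-(prop-2-en-1-yloxy)-4-({[tri(propan-2-yl)silyl]oxy}methyl)phenyl]prop-2-en-1-yl}oxy)methyl]benzene | COc1ccc(COCC(=C)c2ccc(CO[Si](C(C)C)(C(C)C)C(C)C)cc2OCC=C)cc1
F2 | step 7 | 2-[2-(prop-2-en-1-yloxy)-4-({[tri(propan-2-yl)silyl]oxy}methyl)phenyl]prop-2-en-1-ol | C=C(CO)c1ccc(CO[Si](C(C)C)(C(C)C)C(C)C)cc1OCC=C
F3 | step 10 | 1-[2-hydroxy-4-({[tri(propan-2-yl)silyl]oxy}methyl)phenyl]-2-[(4-methoxyphenyl)methoxy]ethan-1-one | COc1ccc(COCC(=O)c2ccc(CO[Si](C(C)C)(C(C)C)C(C)C)cc2O)cc1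
F4 | step 10 | 2-{3-[(4-methoxyphenyl)methoxy]prop-1-en-2-yl}-5-({[tri(propan-2-yl)silyl]oxy}methyl)phenol | COc1ccc(COCC(=C)c2ccc(CO[Si](C(C)C)(C(C)C)C(C)C)cc2O)cc1
F5 | step 10 | 2-{3-[(4-methoxyphenyl)methoxy]prop-1-en-2-yl}-5-({[tri(propan-2-yl)silyl]oxy}methyl)phenyl 2-methylpropanoate | COc1ccc(COCC(=C)c2ccc(CO[Si](C(C)C)(C(C)C)C(C)C)cc2OC(=O)C(C)C)cc1
F6 | step 10 | 2-(3-hydroxyprop-1-en-2-yl)-5-({[tri(propan-2-yl)silyl]oxy}methyl)phenyl 2-methylpropanoate | C=C(CO)c1ccc(CO[Si](C(C)C)(C(C)C)C(C)C)cc1OC(=O)C(C)C
F7 | step 10 | 2-[(2S)-2-(hydroxymethyl)oxiran-2-yl]-5-({[tri(propan-2-yl)silyl]oxy}methyl)phenyl 2-methylpropanoate | OC[C@@]1(c2ccc(CO[Si](C(C)C)(C(C)C)C(C)C)cc2OC(=O)C(C)C)CO1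
F8 | step 11 | {(2R)-2-[4-(hydroxymethyl)-2-(prop-2-en-1-yloxy)phenyl]oxiran-2-yl}methyl pentanoate | CCCCC(=O)OC[C@@]1(c2ccc(CO)cc2OCC=C)CO1
F9 | step 11 | {(2R)-2-[4-(hydroxymethyl)-2-[(tributylstannyl)oxy]phenyl]oxiran-2-yl}methyl pentanoate | CCCCC(=O)OC[C@@]1(c2ccc(CO)cc2O[Sn](CCCC)(CCCC)CCCC)CO1
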